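**Retrosynthetic overview**

1. Last operations: the primary alcohol is released from the prenyl terminus of the (S)-citronellal-derived side chain (alkene cleavage, reduction), and the C4 ester is made by Mitsunobu inversion of a C4 alcohol with (2R)-2-methylbutanoic acid.
2. The lactone ring (closed second) comes from a Mitsunobu lactonisation, with inversion at C7a, of a hydroxy acrylic acid; the acid is made from an acetyl group (enol triflate, hydroxycarbonylation) and the C7a–OH from a C7a–B bond (retention).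
3. The cyclohexene ring (closed first) comes from one Diels–Alder reaction that forms C3a–C4 and C7–C7a: a (1E)-1-silyloxy-2-alkyl-3-methylbutadiene (from (S)-citronellal and 2,2-dimethoxypropane) plus (E)-4-boryl-but-3-en-2-one.
4. Enabling feature: the carbocycle C3a–C4–C5=C6–C7–C7a has its only C=C (C5=C6) exactly between the two bonds to be made, an allylic oxygen on C4 (a 1-oxygenated diene, which fixes the regiochemistry) and a second oxygen on C7a that can travel as boron, so the dienophile is not a deactivated push–pull alkene.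
5. Stereochemical logic: endo addition and the E geometry of the dienophile put C4–O cis and C7a–B trans to the C3a substituent, the opposite of the target at both carbinol carbons; both C–O bonds of the target are therefore formed with inversion, and a chiral Lewis acid sets the ring against the side-chain stereocentre.

Key step: step 5

Assumption: in step 5 the (S)-configured oxazaborolidinium ion is taken to be the catalyst antipode that delivers the diene to the Si face at the α-carbon of the enone, as drawn for the cycloadduct; if a first run shows the opposite sense, the (R)-catalyst is used and nothing else changes.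

**Route**

Step 1
Reactants: 1 (3S)-3,7-dimethyloct-6-enal ((S)-citronellal)
Product: 2 trimethyl{[(3S)-3,7-dimethylocta-1,6-dien-1-yl]oxy}silane (E/Z mixture)
Conditions: Me3SiCl, Et3N, DMF, 80 °C
Reagents that add atoms: chlorotrimethylsilane, C[Si](C)(C)Cl
Why: Silyl enol ether formation makes C2 nucleophilic and removes the free aldehyde, which would otherwise undergo carbonyl-ene cyclisation onto the trisubstituted alkene under the Lewis acid of step 2; the C3 stereocentre is not touched.

Step 2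
Reactants: 2 trimethyl{[(3S)-3,7-dimethylocta-1,6-dien-1-yl]oxy}silane; 3 2,2-dimethoxypropane
Product: 5 3-methyl-2-[(2S)-6-methylhept-5-en-2-yl]but-2-enal, via β-methoxy aldehyde 4 (not isolated)
Conditions: Me3SiOTf (5 mol%), CH2Cl2, −78 °C; then DBU (1,8-diazabicyclo[5.4.0]undec-7-ene), 25–40 °C
Reagents that add atoms: none
Why: Mukaiyama-type addition of the silyl enol ether to the ketal-derived oxocarbenium ion, then E1cB loss of methanol, installs the isopropylidene group at C2; the transient C2 stereocentre disappears.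

Step 3
Reactants: 5 3-methyl-2-[(2S)-6-methylhept-5-en-2-yl]but-2-enal
Product: 6 tert-butyl(dimethyl){[(1E)-3-methyl-2-[(2S)-6-methylhept-5-en-2-yl]buta-1,3-dien-1-yl]oxy}silane
Conditions: tBuMe2SiOTf, Et3N, CH2Cl2, −78 → 0 °C
Reagents that add atoms: tert-butyldimethylsilyl trifluoromethanesulfonate, CC(C)(C)[Si](C)(C)OS(=O)(=O)C(F)(F)F
Why: Silyl dienol ether formation (γ-deprotonation, O-silylation; a deconjugated isopropenyl isomer of 5 would give the same dienolate) should give the (1E)-diene, because the s-trans enal conformer places oxygen anti to the isopropenyl carbon.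

Step 4
Reactants: 7 but-3-yn-2-one
Product: 8 (3E)-4-(4,4,5,5-tetramethyl-1,3,2-dioxaborolan-2-yl)but-3-en-2-one
Conditions: B2pin2, CuCl (5 mol%), Xantphos (4,5-bis(diphenylphosphino)-9,9-dimethylxanthene, 5 mol%), NaOtBu (10 mol%), MeOH (2 equiv), THF, 0 °C → rt
Reagents that add atoms: bis(pinacolato)diboron, CC1(C)OB(OC1(C)C)B1OC(C)(C)C(C)(C)O1
Why: Copper-catalysed conjugate borylation of the ynone (syn borylcupration, protonation by methanol) places boron on the terminal carbon trans to the acetyl group.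

Step 5
Reactants: 6 tert-butyl(dimethyl){[(1E)-3-methyl-2-[(2S)-6-methylhept-5-en-2-yl]buta-1,3-dien-1-yl]oxy}silane; 8 (3E)-4-(4,4,5,5-tetramethyl-1,3,2-dioxaborolan-2-yl)but-3-en-2-one
Product: 9 1-[(1R,2R,6S)-2-{[tert-butyl(dimethyl)silyl]oxy}-4-methyl-3-[(2S)-6-methylhept-5-en-2-yl]-6-(4,4,5,5-tetramethyl-1,3,2-dioxaborolan-2-yl)cyclohex-3-en-1-yl]ethan-1-one
Conditions: (S)-3,3-diphenyl-1-(2-methylphenyl)tetrahydro-1H,3H-pyrrolo[1,2-c][1,3,2]oxazaborole (20 mol%), HNTf2 (20 mol%), CH2Cl2, −78 → −40 °C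
Reagents that add atoms: none
Why: Lewis-acid-catalysed normal-electron-demand Diels–Alder reaction: the protonated oxazaborolidine binds the carbonyl of 8 and lowers its LUMO, and diene 6 adds in a concerted, asynchronous [4+2] cycloaddition in which the unsubstituted diene terminus bonds first to the β-carbon of the enone. The closest known reaction types are oxazaborolidinium-catalysed Diels–Alder reactions of acyclic enones and Diels–Alder reactions of (E)-3-borylpropenoyl dienophiles, used as β-hydroxyacryloyl equivalents, with 1-oxygenated dienes. The only ring closed is the cyclohexene, by suprafacial [4+2] closure of both σ-bonds (C1–C2 and C5–C6 of 9, the later C3a–C4 and C7–C7a bonds). C1 and C2 should become cis through the endo orientation of the acetyl group toward the (1E)-silyloxy diene, C6 trans to C1 because the E geometry of 8 is retained, and the absolute sense is set by the catalyst, which shields one face of the bound enone (attack on the Si face at C3 of 8), the (2S) side-chain centre being a spectator. The step needs ortho regiochemistry (acetyl-bearing carbon next to the silyloxy-bearing carbon), which the 1-silyloxy group secures by making the unsubstituted diene terminus the nucleophilic end, and it needs a dienophile that is not a push–pull alkene, which is why the C7a oxygen travels as boron. The boronate is a bystander in the cycloaddition and becomes the hydroxyl with retention in step 8.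

Step 6
Reactants: 9 1-[(1R,2R,6S)-2-{[tert-butyl(dimethyl)silyl]oxy}-4-methyl-3-[(2S)-6-methylhept-5-en-2-yl]-6-(4,4,5,5-tetramethyl-1,3,2-dioxaborolan-2-yl)cyclohex-3-en-1-yl]ethan-1-one
Product: 10 1-[(1R,2R,6S)-2-{[tert-butyl(dimethyl)silyl]oxy}-4-methyl-3-[(2S)-6-methylhept-5-en-2-yl]-6-(4,4,5,5-tetramethyl-1,3,2-dioxaborolan-2-yl)cyclohex-3-en-1-yl]ethenyl trifluoromethanesulfonate
Conditions: KN(SiMe3)2, THF, −78 °C; then PhNTf2, −78 → 0 °C
Reagents that add atoms: N-phenylbis(trifluoromethanesulfonimide), O=S(=O)(N(c1ccccc1)S(=O)(=O)C(F)(F)F)C(F)(F)F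
Why: Kinetic deprotonation at the unhindered methyl group and O-triflation (enol triflate formation) avoid enolisation toward C1, so the ring stereocentres and the β-silyloxy and β-boryl groups are left alone.

Step 7
Reactants: 10 the enol triflate
Product: 11 2-[(1S,2R,6S)-2-{[tert-butyl(dimethyl)silyl]oxy}-4-methyl-3-[(2S)-6-methylhept-5-en-2-yl]-6-(4,4,5,5-tetramethyl-1,3,2-dioxaborolan-2-yl)cyclohex-3-en-1-yl]prop-2-enoic acid
Conditions: Pd(OAc)2 (5 mol%), Ph2P(CH2)3PPh2 (6 mol%), CO (1 atm), Et3N, DMF/H2O 10:1, 50 °C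
Reagents that add atoms: carbon monoxide, [C-]#[O+]; water, O
Why: Palladium-catalysed hydroxycarbonylation of the alkenyl triflate (oxidative addition, CO insertion, hydrolysis of the acyl palladium) gives the acrylic acid, and the secondary alkyl boronate should not transmetalate under these conditions (the descriptor at C1 changes only through CIP priorities).

Step 8
Reactants: 11 the boryl acrylic acid
Product: 12 2-[(1R,2R,6S)-2-{[tert-butyl(dimethyl)silyl]oxy}-6-hydroxy-4-methyl-3-[(2S)-6-methylhept-5-en-2-yl]cyclohex-3-en-1-yl]prop-2-enoic acid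
Conditions: NaBO3·4H2O, THF/H2O 1:1, rt
Reagents that add atoms: sodium perborate, [Na+].[Na+].O[B-]1(O)OO[B-](O)(O)OO1
Why: Oxidation of the C–B bond (1,2-shift of carbon from boron to oxygen) proceeds with retention, so the C6 hydroxyl stays trans to the acrylic acid side chain.

Step 9
Reactants: 12 the hydroxy acid
Product: 13 (3aR,4R,7aR)-4-{[tert-butyl(dimethyl)silyl]oxy}-6-methyl-3-methylidene-5-[(2S)-6-methylhept-5-en-2-yl]-3a,4,7,7a-tetrahydro-1-benzofuran-2(3H)-one
Conditions: PPh3, DIAD (diisopropyl azodicarboxylate), THF, 0 °C → rt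
Reagents that add atoms: none
Why: Mitsunobu lactonisation: the carboxylate displaces the alkoxyphosphonium group at C7a in an intramolecular SN2 reaction (5-exo-tet), so the ring oxygen arrives with inversion and the lactone is cis-fused.

Step 10
Reactants: 13 the silyl ether lactone
Product: 14 (3aS,4R,7aR)-4-hydroxy-6-methyl-3-methylidene-5-[(2S)-6-methylhept-5-en-2-yl]-3a,4,7,7a-tetrahydro-1-benzofuran-2(3H)-one
Conditions: HF·pyridine, THF, 0 °C → rt
Reagents that add atoms: none
Why: Fluoride-mediated silyl ether cleavage frees the C4 alcohol without touching any stereocentre (the 3a descriptor changes only through CIP priorities).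

Step 11
Reactants: 14 the C4 alcohol; 15 (2R)-2-methylbutanoic acid
Product: 16 (3aR,4S,7aR)-6-methyl-3-methylidene-5-[(2S)-6-methylhept-5-en-2-yl]-2-oxo-2,3,3a,4,7,7a-hexahydro-1-benzofuran-4-yl (2R)-2-methylbutanoate
Conditions: PPh3, DIAD, toluene, 0 °C → rt
Reagents that add atoms: none
Why: Mitsunobu esterification: the carboxylate of 15 attacks C4 from the convex face opposite the lactone with inversion, setting (4S), and since the acid is never activated as an acyl donor its α-stereocentre cannot epimerise through a ketene.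

Step 12
Reactants: 16 the prenyl-terminated ester
Product: 17 (3aR,4S,7aR)-6-methyl-3-methylidene-2-oxo-5-[(2S)-5-oxopentan-2-yl]-2,3,3a,4,7,7a-hexahydro-1-benzofuran-4-yl (2R)-2-methylbutanoate
Conditions: OsO4 (2 mol%), NaIO4 (4 equiv), 2,6-lutidine, dioxane/H2O 3:1, rt
Reagents that add atoms: osmium tetroxide (transfers the oxygen, catalytic), O=[Os](=O)(=O)=O; sodium periodate (terminal oxygen source), [Na+].[O-]I(=O)(=O)=O
Why: Lemieux–Johnson cleavage: the electron-rich, unhindered trisubstituted side-chain alkene should be dihydroxylated faster than the hindered tetrasubstituted ring alkene and the electron-poor methylene lactone, and periodate cleaves the diol to the aldehyde.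

Step 13
Reactants: 17 the aldehyde
Product: 18 (3aR,4S,7aR)-5-[(2S)-5-hydroxypentan-2-yl]-6-methyl-3-methylidene-2-oxo-2,3,3a,4,7,7a-hexahydro-1-benzofuran-4-yl (2R)-2-methylbutanoate (target)
Conditions: NaBH4 (0.5 equiv), MeOH/CH2Cl2 1:1, −78 °C
Reagents that add atoms: none
Why: Hydride reduction of the aldehyde at low temperature should be much faster than conjugate reduction of the α-methylene lactone or attack on the esters.

**Compound list**

1 | (3S)-3,7-dimethyloct-6-enal, (S)-citronellal | O=CC[C@@H](C)CCC=C(C)C | starting material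
2 | trimethyl{[(3S)-3,7-dimethylocta-1,6-dien-1-yl]oxy}silane (E/Z mixture) | C[Si](C)(C)OC=C[C@@H](C)CCC=C(C)C | intermediate
3 | 2,2-dimethoxypropane | COC(C)(C)OC | starting material
4 | 3-methoxy-3-methyl-2-[(2S)-6-methylhept-5-en-2-yl]butanal (C2 epimers, not isolated) | O=CC([C@@H](C)CCC=C(C)C)C(C)(C)OC | intermediate
5 | 3-methyl-2-[(2S)-6-methylhept-5-en-2-yl]but-2-enal | O=CC([C@@H](C)CCC=C(C)C)=C(C)C | intermediate
6 | tert-butyl(dimethyl){[(1E)-3-methyl-2-[(2S)-6-methylhept-5-en-2-yl]buta-1,3-dien-1-yl]oxy}silane | CC(=C)/C(=C/O[Si](C)(C)C(C)(C)C)[C@@H](C)CCC=C(C)C | intermediate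
7 | but-3-yn-2-one | CC(=O)C#C | starting material
8 | (3E)-4-(4,4,5,5-tetramethyl-1,3,2-dioxaborolan-2-yl)but-3-en-2-one | CC(=O)/C=C/B1OC(C)(C)C(C)(C)O1 | intermediate
9 | 1-[(1R,2R,6S)-2-{[tert-butyl(dimethyl)silyl]oxy}-4-methyl-3-[(2S)-6-methylhept-5-en-2-yl]-6-(4,4,5,5-tetramethyl-1,3,2-dioxaborolan-2-yl)cyclohex-3-en-1-yl]ethan-1-one | CC(=O)[C@H]1[C@@H](O[Si](C)(C)C(C)(C)C)C([C@@H](C)CCC=C(C)C)=C(C)C[C@@H]1B2OC(C)(C)C(C)(C)O2 | intermediate
10 | 1-[(1R,2R,6S)-2-{[tert-butyl(dimethyl)silyl]oxy}-4-methyl-3-[(2S)-6-methylhept-5-en-2-yl]-6-(4,4,5,5-tetramethyl-1,3,2-dioxaborolan-2-yl)cyclohex-3-en-1-yl]ethenyl trifluoromethanesulfonate | C=C(OS(=O)(=O)C(F)(F)F)[C@H]1[C@@H](O[Si](C)(C)C(C)(C)C)C([C@@H](C)CCC=C(C)C)=C(C)C[C@@H]1B2OC(C)(C)C(C)(C)O2 | intermediate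
11 | 2-[(1S,2R,6S)-2-{[tert-butyl(dimethyl)silyl]oxy}-4-methyl-3-[(2S)-6-methylhept-5-en-2-yl]-6-(4,4,5,5-tetramethyl-1,3,2-dioxaborolan-2-yl)cyclohex-3-en-1-yl]prop-2-enoic acid | C=C(C(=O)O)[C@H]1[C@@H](O[Si](C)(C)C(C)(C)C)C([C@@H](C)CCC=C(C)C)=C(C)C[C@@H]1B2OC(C)(C)C(C)(C)O2 | intermediate
12 | 2-[(1R,2R,6S)-2-{[tert-butyl(dimethyl)silyl]oxy}-6-hydroxy-4-methyl-3-[(2S)-6-methylhept-5-en-2-yl]cyclohex-3-en-1-yl]prop-2-enoic acid | C=C(C(=O)O)[C@H]1[C@@H](O[Si](C)(C)C(C)(C)C)C([C@@H](C)CCC=C(C)C)=C(C)C[C@@H]1O | intermediate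
13 | (3aR,4R,7aR)-4-{[tert-butyl(dimethyl)silyl]oxy}-6-methyl-3-methylidene-5-[(2S)-6-methylhept-5-en-2-yl]-3a,4,7,7a-tetrahydro-1-benzofuran-2(3H)-one | C=C1C(=O)O[C@@H]2CC(C)=C([C@@H](C)CCC=C(C)C)[C@H](O[Si](C)(C)C(C)(C)C)[C@H]12 | intermediate
14 | (3aS,4R,7aR)-4-hydroxy-6-methyl-3-methylidene-5-[(2S)-6-methylhept-5-en-2-yl]-3a,4,7,7a-tetrahydro-1-benzofuran-2(3H)-one | C=C1C(=O)O[C@@H]2CC(C)=C([C@@H](C)CCC=C(C)C)[C@H](O)[C@H]12 | intermediate
15 | (2R)-2-methylbutanoic acid | CC[C@@H](C)C(=O)O | starting material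
16 | (3aR,4S,7aR)-6-methyl-3-methylidene-5-[(2S)-6-methylhept-5-en-2-yl]-2-oxo-2,3,3a,4,7,7a-hexahydro-1-benzofuran-4-yl (2R)-2-methylbutanoate | C=C1C(=O)O[C@@H]2CC(C)=C([C@@H](C)CCC=C(C)C)[C@@H](OC(=O)[C@H](C)CC)[C@H]12 | intermediate
17 | (3aR,4S,7aR)-6-methyl-3-methylidene-2-oxo-5-[(2S)-5-oxopentan-2-yl]-2,3,3a,4,7,7a-hexahydro-1-benzofuran-4-yl (2R)-2-methylbutanoate | C=C1C(=O)O[C@@H]2CC(C)=C([C@@H](C)CCC=O)[C@@H](OC(=O)[C@H](C)CC)[C@H]12 | intermediate
18 | (3aR,4S,7aR)-5-[(2S)-5-hydroxypentan-2-yl]-6-methyl-3-methylidene-2-oxo-2,3,3a,4,7,7a-hexahydro-1-benzofuran-4-yl (2R)-2-methylbutanoate | C=C1C(=O)O[C@@H]2CC(C)=C([C@@H](C)CCCO)[C@@H](OC(=O)[C@H](C)CC)[C@H]12 | target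

**Step count and risks**

Total steps: 13. Longest linear sequence: 12 steps (steps 1–3 and 5–13; step 4 is a one-step branch).

Step 5 (key step). What may go wrong: desilylative Mukaiyama–Michael addition without ring closure, or too little catalyst control over which diene and dienophile faces pair against the existing side-chain stereocentre. Fallback, setting out from diene 6 and coming back at ketone 9: the enone is replaced by a two-point-binding acyl oxazolidinone, a dienophile class for which chiral titanium diolate catalysis with oxygenated dienes is established. Oxazolidin-2-one is N-acylated with propiolic acid (pivaloyl chloride, Et3N, LiCl) to 3-(prop-2-ynoyl)-1,3-oxazolidin-2-one F1. The borylation conditions of step 4 convert this into 3-[(2E)-3-(4,4,5,5-tetramethyl-1,3,2-dioxaborolan-2-yl)prop-2-enoyl]-1,3-oxazolidin-2-one F2. Cycloaddition of F2 with 6 under TiCl2(OiPr)2 and (4S,5S)-2,2-dimethyl-α,α,α′,α′-tetraphenyl-1,3-dioxolane-4,5-dimethanol (or its antipode, matched to the same facial sense) with 4 Å molecular sieves in toluene should give the imide cycloadduct F3 with the same regio- and endo course. AlMe3 and MeNHOMe·HCl convert F3 into the Weinreb amide F4, and MeMgBr at −78 °C returns ketone 9.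

Step 11. What may go wrong: ionisation of the allylic alkoxyphosphonium ion (loss of stereospecificity, SN2′ attack at C6) or elimination to a diene, because the carboxylate of 15 is a weak nucleophile at a hindered carbon. Fallback, setting out from alcohol 14 and coming back at ester 16: inversion and acylation are separated. Mitsunobu reaction of 14 with the more acidic 4-nitrobenzoic acid (PPh3, DIAD, toluene) gives the inverted (3aR,4S,7aR)-6-methyl-3-methylidene-5-[(2S)-6-methylhept-5-en-2-yl]-2-oxo-2,3,3a,4,7,7a-hexahydro-1-benzofuran-4-yl 4-nitrobenzoate F5. Short methanolysis (K2CO3, MeOH, 0 °C) cleaves only this activated ester to (3aS,4S,7aR)-4-hydroxy-6-methyl-3-methylidene-5-[(2S)-6-methylhept-5-en-2-yl]-3a,4,7,7a-tetrahydro-1-benzofuran-2(3H)-one F6. Steglich esterification of F6 with 15 (N,N′-dicyclohexylcarbodiimide, 4-(dimethylamino)pyridine, CH2Cl2, 0 °C) then gives 16 with retention.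

Step 12. What may go wrong: over-oxidation, that is dihydroxylation of the methylene lactone or the ring alkene alongside the side-chain alkene, followed in step 13 by competing conjugate reduction. Fallback, setting out from ester 16 and coming back at target 18: the Michael acceptor is masked before the oxidation. Thiophenol and Et3N add to the methylene lactone of 16 to give (3aR,4S,7aR)-6-methyl-5-[(2S)-6-methylhept-5-en-2-yl]-2-oxo-3-[(phenylsulfanyl)methyl]-2,3,3a,4,7,7a-hexahydro-1-benzofuran-4-yl (2R)-2-methylbutanoate F7 (C3 epimers, of no consequence). OsO4/NaIO4 then cleaves the side-chain alkene and oxidises the sulfide in the same pot, giving the 3-[(benzenesulfinyl)methyl] aldehyde F8. NaBH4 reduces the aldehyde to the 3-[(benzenesulfinyl)methyl] alcohol F9 with no Michael acceptor present. Thermolysis (toluene, 110 °C, CaCO3) expels benzenesulfenic acid by syn-elimination and regenerates the methylene lactone, which is 18.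

**Further compounds**

F1 | step 5 | 3-(prop-2-ynoyl)-1,3-oxazolidin-2-one | C#CC(=O)N1CCOC1=O
F2 | step 5 | 3-[(2E)-3-(4,4,5,5-tetramethyl-1,3,2-dioxaborolan-2-yl)prop-2-enoyl]-1,3-oxazolidin-2-one | O=C(/C=C/B1OC(C)(C)C(C)(C)O1)N1CCOC1=O
F3 | step 5 | 3-{[(1R,2R,6S)-2-{[tert-butyl(dimethyl)silyl]oxy}-4-methyl-3-[(2S)-6-methylhept-5-en-2-yl]-6-(4,4,5,5-tetramethyl-1,3,2-dioxaborolan-2-yl)cyclohex-3-en-1-yl]carbonyl}-1,3-oxazolidin-2-one | O=C([C@H]1[C@@H](O[Si](C)(C)C(C)(C)C)C([C@@H](C)CCC=C(C)C)=C(C)C[C@@H]1B2OC(C)(C)C(C)(C)O2)N3CCOC3=O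
F4 | step 5 | (1R,2R,6S)-2-{[tert-butyl(dimethyl)silyl]oxy}-N-methoxy-N,4-dimethyl-3-[(2S)-6-methylhept-5-en-2-yl]-6-(4,4,5,5-tetramethyl-1,3,2-dioxaborolan-2-yl)cyclohex-3-ene-1-carboxamide | CON(C)C(=O)[C@H]1[C@@H](O[Si](C)(C)C(C)(C)C)C([C@@H](C)CCC=C(C)C)=C(C)C[C@@H]1B2OC(C)(C)C(C)(C)O2
F5 | step 11 | (3aR,4S,7aR)-6-methyl-3-methylidene-5-[(2S)-6-methylhept-5-en-2-yl]-2-oxo-2,3,3a,4,7,7a-hexahydro-1-benzofuran-4-yl 4-nitrobenzoate | C=C1C(=O)O[C@@H]2CC(C)=C([C@@H](C)CCC=C(C)C)[C@@H](OC(=O)c3ccc(cc3)[N+](=O)[O-])[C@H]12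
F6 | step 11 | (3aS,4S,7aR)-4-hydroxy-6-methyl-3-methylidene-5-[(2S)-6-methylhept-5-en-2-yl]-3a,4,7,7a-tetrahydro-1-benzofuran-2(3H)-one | C=C1C(=O)O[C@@H]2CC(C)=C([C@@H](C)CCC=C(C)C)[C@@H](O)[C@H]12
F7 | step 12 | (3aR,4S,7aR)-6-methyl-5-[(2S)-6-methylhept-5-en-2-yl]-2-oxo-3-[(phenylsulfanyl)methyl]-2,3,3a,4,7,7a-hexahydro-1-benzofuran-4-yl (2R)-2-methylbutanoate (C3 epimers) | C(Sc3ccccc3)C1C(=O)O[C@@H]2CC(C)=C([C@@H](C)CCC=C(C)C)[C@@H](OC(=O)[C@H](C)CC)[C@H]12
F8 | step 12 | (3aR,4S,7aR)-3-[(benzenesulfinyl)methyl]-6-methyl-2-oxo-5-[(2S)-5-oxopentan-2-yl]-2,3,3a,4,7,7a-hexahydro-1-benzofuran-4-yl (2R)-2-methylbutanoate (C3 and sulfur epimers) | C(S(=O)c3ccccc3)C1C(=O)O[C@@H]2CC(C)=C([C@@H](C)CCC=O)[C@@H](OC(=O)[C@H](C)CC)[C@H]12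
F9 | step 12 | (3aR,4S,7aR)-3-[(benzenesulfinyl)methyl]-5-[(2S)-5-hydroxypentan-2-yl]-6-methyl-2-oxo-2,3,3a,4,7,7a-hexahydro-1-benzofuran-4-yl (2R)-2-methylbutanoate (C3 and sulfur epimers) | C(S(=O)c3ccccc3)C1C(=O)O[C@@H]2CC(C)=C([C@@H](C)CCCO)[C@@H](OC(=O)[C@H](C)CC)[C@H]12
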